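**Retrosynthetic overview**

1. Alkyne hydration (ethynyl to acetyl) and angeloylation lead back to a tricyclic ethynyl alcohol; opening its tetrahydropyran at the O–CH2 bond (oxa-Michael onto an α-methylene-γ-butyrolactone) gives a nine-membered lactone diol.
2. Key disconnection: the bond between the alkyl oxygen of the nine-membered lactone and the quaternary carbon. Forward, the carboxylate of a (Z)-2-methyl enoic acid opens a 2,3-epoxy alcohol at its tertiary propargylic carbon with inversion and closes the nine-membered ring.
3. Enabling feature: the quaternary ring carbon (O-acyl, CH3, acetyl) is bonded to the tetrahydropyran O–CH carbon, which is bonded to the angelate-bearing CH. These three contiguous C–O carbons are a 2,3-epoxy alcohol opened at C-3, and carrying the acetyl as ethynyl makes C-3 propargylic.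
4. The seco acid comes from Z-selective olefination of an aldehyde made by Lewis acid allylation of an epoxy aldehyde (Sharpless epoxidation of (Z)-3-methylpent-2-en-4-yn-1-ol) with a butenolide allylstannane (ring-closing metathesis route from (S)-but-3-ene-1,2-diol).
5. Ring order: γ-lactone (step 3), oxirane (step 5), nine-membered lactone (step 13), tetrahydropyran (step 14).

Key step: step 13

Assumption: the phosphonate for the olefination is made and used as the racemate (its stereocentre becomes sp2), and the diol and the enynol building blocks are used as the single (S) enantiomer and the single Z isomer.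

**Step 1**
Reactants: 1 (S)-but-3-ene-1,2-diol
Product: 2 (2S)-1-[(tert-butyldiphenylsilyl)oxy]but-3-en-2-ol
Conditions: TBDPSCl, imidazole, CH2Cl2, 0 °C
Reagents that add atoms: tert-butyl(chloro)diphenylsilane, CC(C)(C)[Si](Cl)(c1ccccc1)c1ccccc1
Why: Silyl ether formation is selective for the unhindered primary hydroxyl of the 1,2-diol, and the stereocentre of 1 (later the γ-lactone carbon that carries the enoate arm) is not touched.

**Step 2**
Reactants: 2 (2S)-1-[(tert-butyldiphenylsilyl)oxy]but-3-en-2-ol; 3 2-(bromomethyl)prop-2-enoic acid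
Product: 4 (2S)-1-[(tert-butyldiphenylsilyl)oxy]but-3-en-2-yl 2-(bromomethyl)prop-2-enoate
Conditions: DCC, DMAP (5 mol %), CH2Cl2, 0 °C
Reagents that add atoms: none
Why: Steglich esterification acylates the secondary allylic alcohol under neutral conditions that leave the allylic bromide and the stereocentre intact.

**Step 3**
Reactants: 4 (2S)-1-[(tert-butyldiphenylsilyl)oxy]but-3-en-2-yl 2-(bromomethyl)prop-2-enoate
Product: 5 (5S)-3-(bromomethyl)-5-{[(tert-butyldiphenylsilyl)oxy]methyl}furan-2(5H)-one
Conditions: second-generation Hoveyda–Grubbs catalyst (5 mol %), toluene (5 mM), 80 °C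
Reagents that add atoms: none
Why: Ring-closing metathesis between the vinyl group and the 1,1-disubstituted acrylate closes the unsaturated five-membered lactone with loss of ethene, the ring size enforcing the cis ring alkene.

**Step 4**
Reactants: 5 (5S)-3-(bromomethyl)-5-{[(tert-butyldiphenylsilyl)oxy]methyl}furan-2(5H)-one
Product: 6 (5S)-5-{[(tert-butyldiphenylsilyl)oxy]methyl}-3-[(tributylstannyl)methyl]furan-2(5H)-one
Conditions: (Bu3Sn)2, Pd2(dba)3 (2.5 mol %), THF, 23 °C
Reagents that add atoms: hexabutylditin, CCCC[Sn](CCCC)(CCCC)[Sn](CCCC)(CCCC)CCCC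
Why: Pd-catalysed stannylation of the allylic bromide (oxidative addition to zerovalent palladium, transmetalation with the ditin, reductive elimination) places tin on the exocyclic CH2 so that the conjugated ring alkene is kept.

**Step 5**
Reactants: 7 (2Z)-3-methylpent-2-en-4-yn-1-ol
Product: 8 [(2S,3R)-3-ethynyl-3-methyloxiran-2-yl]methanol
Conditions: Ti(OiPr)4 (10 mol %), L-(+)-diethyl tartrate (12 mol %), t-BuOOH, 4 Å molecular sieves, CH2Cl2, −20 °C
Reagents that add atoms: tert-butyl hydroperoxide, CC(C)(C)OO
Why: Sharpless asymmetric epoxidation of the primary allylic alcohol, in which the L-(+)-tartrate selects the alkene face and the syn-specific oxygen transfer turns the Z geometry into the relative configuration of the two new stereocentres (ethynyl cis to CH2OH).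

**Step 6**
Reactants: 8 [(2S,3R)-3-ethynyl-3-methyloxiran-2-yl]methanol
Product: 9 (2R,3R)-3-ethynyl-3-methyloxirane-2-carbaldehyde
Conditions: TEMPO (10 mol %), PhI(OAc)2, CH2Cl2, 0 to 23 °C; used as a solution
Reagents that add atoms: none
Why: Oxoammonium (TEMPO) oxidation with PhI(OAc)2 as terminal oxidant gives the epoxy aldehyde under neutral conditions without opening the epoxide, the descriptor at C-2 changing by the priority rules only.

**Step 7**
Reactants: 6 (5S)-5-{[(tert-butyldiphenylsilyl)oxy]methyl}-3-[(tributylstannyl)methyl]furan-2(5H)-one; 9 (2R,3R)-3-ethynyl-3-methyloxirane-2-carbaldehyde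
Product: 10 (4R,5S)-5-{[(tert-butyldiphenylsilyl)oxy]methyl}-4-{(S)-[(2S,3R)-3-ethynyl-3-methyloxiran-2-yl](hydroxy)methyl}-3-methylideneoxolan-2-one
Conditions: BF3·OEt2, CH2Cl2, −78 °C; aq. NaHCO3
Reagents that add atoms: none
Why: Lewis acid promoted SE2' allylation of the aldehyde by the allylstannane through an open antiperiplanar transition state forms the C–C bond at the former butenolide β-carbon anti to the silyloxymethyl group (new ring stereocentre, trans), gives the syn relation between the new carbinol and that ring carbon, and attacks the aldehyde face predicted by the Felkin–Anh model (anti to the epoxide C–O bond), the three preferences being matched.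

**Step 8**
Reactants: 10 (4R,5S)-5-{[(tert-butyldiphenylsilyl)oxy]methyl}-4-{(S)-[(2S,3R)-3-ethynyl-3-methyloxiran-2-yl](hydroxy)methyl}-3-methylideneoxolan-2-one
Product: 11 (4R,5S)-4-{(S)-[(2S,3R)-3-ethynyl-3-methyloxiran-2-yl](hydroxy)methyl}-5-(hydroxymethyl)-3-methylideneoxolan-2-one
Conditions: TBAF, AcOH, THF, 0 to 23 °C
Reagents that add atoms: none
Why: Fluoride-mediated desilylation buffered with acetic acid frees the primary alcohol without base-induced epoxide migration or conjugate addition to the methylene lactone.

**Step 9**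
Reactants: 11 (4R,5S)-4-{(S)-[(2S,3R)-3-ethynyl-3-methyloxiran-2-yl](hydroxy)methyl}-5-(hydroxymethyl)-3-methylideneoxolan-2-one
Product: 12 (2S,3R)-3-{(S)-[(2S,3R)-3-ethynyl-3-methyloxiran-2-yl](hydroxy)methyl}-4-methylidene-5-oxooxolane-2-carbaldehyde
Conditions: TEMPO (10 mol %), PhI(OAc)2, CH2Cl2, 0 to 23 °C; used crude
Reagents that add atoms: none
Why: TEMPO/PhI(OAc)2 oxidation is selective for the primary over the hindered secondary alcohol and should give the α-acyloxy aldehyde without epimerization.

**Step 10**
Reactants: 13 2-bromopropanoyl bromide; 14 2-(trimethylsilyl)ethanol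
Product: 15 2-(trimethylsilyl)ethyl 2-bromopropanoate (racemic)
Conditions: pyridine, CH2Cl2, 0 °C
Reagents that add atoms: none
Why: Nucleophilic acyl substitution of the acid bromide by the alcohol gives the fluoride-labile ester.

**Step 11**
Reactants: 15 2-(trimethylsilyl)ethyl 2-bromopropanoate; 16 diphenyl phosphite
Product: 17 2-(trimethylsilyl)ethyl 2-(diphenoxyphosphoryl)propanoate (racemic)
Conditions: Et3N, CH2Cl2, 0 to 23 °C
Reagents that add atoms: none
Why: Michaelis–Becker-type P-alkylation of the phosphite anion by the α-bromo ester gives the diaryl phosphonate needed for Z-selective olefination.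

**Step 12**
Reactants: 12 (2S,3R)-3-{(S)-[(2S,3R)-3-ethynyl-3-methyloxiran-2-yl](hydroxy)methyl}-4-methylidene-5-oxooxolane-2-carbaldehyde; 17 2-(trimethylsilyl)ethyl 2-(diphenoxyphosphoryl)propanoate
Product: 18 2-(trimethylsilyl)ethyl (2Z)-3-[(2R,3R)-3-{(S)-[(2S,3R)-3-ethynyl-3-methyloxiran-2-yl](hydroxy)methyl}-4-methylidene-5-oxooxolan-2-yl]-2-methylprop-2-enoate
Conditions: NaH (anion of 17 pre-formed), THF, −78 to −20 °C; aq. NH4Cl
Reagents that add atoms: none
Why: Ando-type Horner–Wadsworth–Emmons olefination, in which the electron-poor diaryl phosphonate makes oxaphosphetane collapse fast and so delivers the Z trisubstituted enoate (ester cis to the lactone carbon), while the pre-formed sodium phosphonate is not basic enough to touch the free hydroxyl or the α-stereocentre.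

**Step 13**
Reactants: 18 2-(trimethylsilyl)ethyl (2Z)-3-[(2R,3R)-3-{(S)-[(2S,3R)-3-ethynyl-3-methyloxiran-2-yl](hydroxy)methyl}-4-methylidene-5-oxooxolan-2-yl]-2-methylprop-2-enoate
Product: 20 nine-membered lactone diol (bicyclic dilactone; full description in the compound list), via seco acid 19 (not isolated)
Conditions: TASF [tris(dimethylamino)sulfonium difluorotrimethylsilicate], DMF, 0 °C; then added slowly to Ti(OiPr)4 (2 equiv), CH2Cl2 (final 1 mM), 0 to 23 °C; aq. NH4Cl
Reagents that add atoms: none
Why: Proposed new method: fluoride cleaves the 2-(trimethylsilyl)ethyl ester to the carboxylate of 19, which Ti(OiPr)4 binds together with the alkoxide of the 2,3-epoxy alcohol, and the carboxylate oxygen then attacks the distal, tertiary propargylic epoxide carbon (C-3) from the side opposite to the C–O bond that breaks (SN2). The closest known reaction type is the Ti(OiPr)4-mediated C-3-selective opening of 2,3-epoxy alcohols by carboxylic acids, known between two molecules, together with the lactonization of epoxy acids to five- and six-membered rings; its use for a medium ring is new. The nine-membered lactone closes in a 9-endo-tet mode, helped by the Z alkene and by the trans-disposed arms on the γ-lactone, which hold acid and epoxide within reach. The new quaternary stereocentre is controlled by the epoxide configuration set in step 5 (inversion at C-3, R to S), while the neighbouring carbon keeps its C–O bond and becomes the free secondary alcohol that closes the tetrahydropyran in step 14. The step needs attack at C-3 and not at C-2 (8-exo), substitution and not ionization to an enyne diol, and ring closure and not oligomerization; the tetravalent titanium chelate and the propargylic activation direct the nucleophile to C-3, the weak Lewis acid keeps the opening SN2-like, and high dilution favours the ring.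

**Step 14**
Reactants: 20 nine-membered lactone diol
Product: 21 tricyclic ethynyl alcohol (target skeleton with C≡CH for acetyl and OH for the angelate)
Conditions: DBU (20 mol %), CH2Cl2, 0 °C
Reagents that add atoms: none
Why: Intramolecular oxa-Michael addition (6-endo-trig) of the secondary hydroxyl next to the quaternary carbon to the exo-methylene lactone closes the tetrahydropyran, the other hydroxyl being left out because it would need a 5-endo-trig closure, and protonation of the lactone enolate sets the α-carbon to the cis ring fusion, the thermodynamic and only unstrained junction.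

**Step 15**
Reactants: 21 tricyclic ethynyl alcohol; 22 angelic acid [(2Z)-2-methylbut-2-enoic acid]
Product: 24 ethynyl angelate (21 acylated at its hydroxyl), via mixed anhydride 23 (not isolated)
Conditions: 22, 2,4,6-trichlorobenzoyl chloride, Et3N, toluene, 23 °C; then 21, toluene, 80 °C
Reagents that add atoms: 2,4,6-trichlorobenzoyl chloride, O=C(Cl)c1c(Cl)cc(Cl)cc1Cl (its atoms are carried in 23 only)
Why: Yamaguchi-type esterification through the mixed anhydride acylates the last free hydroxyl, and heating without a nucleophilic catalyst avoids isomerization of the angelate to the tiglate.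

**Step 16**
Reactants: 24 ethynyl angelate
Product: 25 CNP0342803.2 (target)
Conditions: Ph3PAuCl (5 mol %), AgSbF6 (5 mol %), 1,4-dioxane/H2O (10:1), 23 °C
Reagents that add atoms: water, O
Why: Markovnikov hydration of the terminal alkyne catalysed by monovalent gold, directed by 5-exo-dig participation of the neighbouring ester carbonyl, gives the methyl ketone without breaking the C–O bond of the quaternary centre, whose descriptor changes from S to R by the priority rules only.

**Compound list**

1 | (S)-but-3-ene-1,2-diol | OC[C@@H](O)C=C | starting material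
2 | (2S)-1-[(tert-butyldiphenylsilyl)oxy]but-3-en-2-ol | CC(C)(C)[Si](c1ccccc1)(c1ccccc1)OC[C@@H](O)C=C | intermediate
3 | 2-(bromomethyl)prop-2-enoic acid | C=C(CBr)C(=O)O | starting material
4 | (2S)-1-[(tert-butyldiphenylsilyl)oxy]but-3-en-2-yl 2-(bromomethyl)prop-2-enoate | C=C(CBr)C(=O)O[C@H](CO[Si](c1ccccc1)(c1ccccc1)C(C)(C)C)C=C | intermediate
5 | (5S)-3-(bromomethyl)-5-{[(tert-butyldiphenylsilyl)oxy]methyl}furan-2(5H)-one | BrCC1=C[C@@H](CO[Si](c2ccccc2)(c2ccccc2)C(C)(C)C)OC1=O | intermediate
6 | (5S)-5-{[(tert-butyldiphenylsilyl)oxy]methyl}-3-[(tributylstannyl)methyl]furan-2(5H)-one | CCCC[Sn](CCCC)(CCCC)CC1=C[C@@H](CO[Si](c2ccccc2)(c2ccccc2)C(C)(C)C)OC1=O | intermediate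
7 | (2Z)-3-methylpent-2-en-4-yn-1-ol | C#C/C(C)=C\CO | starting material
8 | [(2S,3R)-3-ethynyl-3-methyloxiran-2-yl]methanol | OC[C@@H]1O[C@]1(C)C#C | intermediate
9 | (2R,3R)-3-ethynyl-3-methyloxirane-2-carbaldehyde | O=C[C@@H]1O[C@]1(C)C#C | intermediate
10 | (4R,5S)-5-{[(tert-butyldiphenylsilyl)oxy]methyl}-4-{(S)-[(2S,3R)-3-ethynyl-3-methyloxiran-2-yl](hydroxy)methyl}-3-methylideneoxolan-2-one | C=C1C(=O)O[C@H](CO[Si](c2ccccc2)(c2ccccc2)C(C)(C)C)[C@H]1[C@H](O)[C@@H]3O[C@]3(C)C#C | intermediate
11 | (4R,5S)-4-{(S)-[(2S,3R)-3-ethynyl-3-methyloxiran-2-yl](hydroxy)methyl}-5-(hydroxymethyl)-3-methylideneoxolan-2-one | C=C1C(=O)O[C@H](CO)[C@H]1[C@H](O)[C@@H]2O[C@]2(C)C#C | intermediate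
12 | (2S,3R)-3-{(S)-[(2S,3R)-3-ethynyl-3-methyloxiran-2-yl](hydroxy)methyl}-4-methylidene-5-oxooxolane-2-carbaldehyde | C=C1C(=O)O[C@H](C=O)[C@H]1[C@H](O)[C@@H]2O[C@]2(C)C#C | intermediate
13 | 2-bromopropanoyl bromide | CC(Br)C(=O)Br | starting material
14 | 2-(trimethylsilyl)ethanol | C[Si](C)(C)CCO | starting material
15 | 2-(trimethylsilyl)ethyl 2-bromopropanoate (racemic) | CC(Br)C(=O)OCC[Si](C)(C)C | intermediate
16 | diphenyl phosphite | O=[PH](Oc1ccccc1)Oc1ccccc1 | starting material
17 | 2-(trimethylsilyl)ethyl 2-(diphenoxyphosphoryl)propanoate (racemic) | CC(C(=O)OCC[Si](C)(C)C)P(=O)(Oc1ccccc1)Oc1ccccc1 | intermediate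
18 | 2-(trimethylsilyl)ethyl (2Z)-3-[(2R,3R)-3-{(S)-[(2S,3R)-3-ethynyl-3-methyloxiran-2-yl](hydroxy)methyl}-4-methylidene-5-oxooxolan-2-yl]-2-methylprop-2-enoate | C=C1C(=O)O[C@H](/C=C(/C)C(=O)OCC[Si](C)(C)C)[C@H]1[C@H](O)[C@@H]2O[C@]2(C)C#C | intermediate
19 | seco acid: (2Z)-3-[(2R,3R)-3-{(S)-[(2S,3R)-3-ethynyl-3-methyloxiran-2-yl](hydroxy)methyl}-4-methylidene-5-oxooxolan-2-yl]-2-methylprop-2-enoic acid | C=C1C(=O)O[C@H](/C=C(/C)C(=O)O)[C@H]1[C@H](O)[C@@H]2O[C@]2(C)C#C | intermediate
20 | nine-membered lactone diol: (Z)-2-methyl enoate lactone ring trans-fused to the α-methylene-γ-butyrolactone at its β- and γ-carbons (R, R); the ring carbon on the lactone oxygen is quaternary (CH3, C≡CH; S) and is followed by two CH(OH) carbons (S, S) | O[C@H]1[C@H]2C(=C)C(=O)O[C@@H]2/C=C(/C)C(=O)O[C@@](C)(C#C)[C@H]1O | intermediate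
21 | tricyclic ethynyl alcohol: cis-fused tetrahydropyran/γ-lactone bridged by the (Z)-nine-membered lactone, C≡CH in place of acetyl, free OH in place of the angelate; carbinol carbon S, O–CH carbon of the tetrahydropyran S, quaternary carbon S, lactone β-carbon R, γ-carbon R, α-carbon S | O[C@H]1[C@@H]2[C@H]3/C=C(/C)C(=O)O[C@@](C)(C#C)[C@H]1OC[C@H]2C(=O)O3 | intermediate
22 | angelic acid, (2Z)-2-methylbut-2-enoic acid | C/C=C(/C)C(=O)O | starting material
23 | (2Z)-2-methylbut-2-enoic 2,4,6-trichlorobenzoic anhydride | C/C=C(/C)C(=O)OC(=O)c1c(Cl)cc(Cl)cc1Cl | intermediate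
24 | ethynyl angelate: 21 with its hydroxyl esterified by angelic acid (ester-bearing carbon S, lactone β-carbon now S by priority change, other centres as in 21) | C/C=C(/C)C(=O)O[C@H]1[C@@H]2[C@H]3/C=C(/C)C(=O)O[C@@](C)(C#C)[C@H]1OC[C@H]2C(=O)O3 | intermediate
25 | CNP0342803.2: angelate of the tricyclic acetyl lactone (angelate-bearing carbon S, O–CH carbon of the tetrahydropyran S, quaternary carbon R, lactone β-carbon S, γ-carbon R, α-carbon S) | C/C=C(/C)C(=O)O[C@H]1[C@@H]2[C@H]3/C=C(/C)C(=O)O[C@@](C)(C(C)=O)[C@H]1OC[C@H]2C(=O)O3 | target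

**Summary**

Total step count: 16. Longest linear sequence: 12 steps (steps 1–4, 7–9, 12–16).

Steps most likely to fail:

Step 13 (key step). The tertiary propargylic epoxide carbon may ionize before the carboxylate arrives, which would lead to elimination or loss of stereospecificity. Intermolecular esterification may outrun the medium-ring closure, and the neighbouring titanium alkoxide may transesterify the γ-lactone. The fallback sets out from 10 and returns at 21 and uses known reaction types only. Phosphonate 17 is cleaved with TASF to 2-(diphenoxyphosphoryl)propanoic acid F1, which serves as the external nucleophile in the Ti(OiPr)4-mediated C-3 opening of epoxy alcohol 10 and gives the tertiary phosphonopropanoate diol F2. DBU closes the tetrahydropyran by oxa-Michael addition to the bicyclic silyl ether F3. TBAF/AcOH gives the primary alcohol F4, and TEMPO/PhI(OAc)2 the aldehyde F5. An intramolecular Ando-type Horner–Wadsworth–Emmons reaction (NaH, THF, high dilution) then closes the nine-membered ring at the C=C bond, where the ring enforces the Z geometry, and gives 21.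

Step 7. The Lewis acid may open or rearrange the epoxy aldehyde before C–C bond formation, the acyl-substituted allylstannane may react too slowly, and Felkin control may erode. The fallback sets out from 6 and 7 and returns at 10. Enynol 7 is oxidized with MnO2 to (2Z)-3-methylpent-2-en-4-ynal F6, which is allylated by 6 with BF3·OEt2 through the same open transition state to give the syn enynyl carbinol F7. Sharpless epoxidation of this secondary allylic alcohol (Ti(OiPr)4, L-(+)-diisopropyl tartrate, t-BuOOH) is a matched case, in which reagent control and the erythro preference point to the same alkene face, and gives 10.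

Step 15. The hindered secondary hydroxyl may acylate slowly, so that isomerization of the angelate to the tiglate or acyl transfer from the tertiary ester competes. The fallback sets out from 21 and returns at 24. Alcohol 21 is esterified with 2-(diphenoxyphosphoryl)propanoic acid F1 (DCC, DMAP) to the phosphonate ester F8, and Ando-type olefination of F8 with acetaldehyde (NaH, THF, −78 °C) builds the angelate double bond with Z geometry on the substrate and gives 24.

**Further compounds**

F1 | step 13 | 2-(diphenoxyphosphoryl)propanoic acid (racemic) | CC(C(=O)O)P(=O)(Oc1ccccc1)Oc1ccccc1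
F2 | step 13 | tertiary phosphonopropanoate diol: 10 with the epoxide opened at C-3 by F1 (ester on the quaternary propargylic carbon, two free secondary hydroxyls) | C=C1C(=O)O[C@H](CO[Si](c2ccccc2)(c2ccccc2)C(C)(C)C)[C@H]1[C@H](O)[C@H](O)[C@](C)(C#C)OC(=O)C(C)P(=O)(Oc2ccccc2)Oc2ccccc2
F3 | step 13 | bicyclic silyl ether: cis-fused tetrahydropyran/γ-lactone from oxa-Michael closure of F2 | O[C@H]1[C@@H]2[C@@H](CO[Si](c3ccccc3)(c3ccccc3)C(C)(C)C)OC(=O)[C@@H]2CO[C@@H]1[C@](C)(C#C)OC(=O)C(C)P(=O)(Oc3ccccc3)Oc3ccccc3
F4 | step 13 | primary alcohol from desilylation of F3 | O[C@H]1[C@@H]2[C@@H](CO)OC(=O)[C@@H]2CO[C@@H]1[C@](C)(C#C)OC(=O)C(C)P(=O)(Oc3ccccc3)Oc3ccccc3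
F5 | step 13 | aldehyde from oxidation of F4 | O[C@H]1[C@@H]2[C@@H](C=O)OC(=O)[C@@H]2CO[C@@H]1[C@](C)(C#C)OC(=O)C(C)P(=O)(Oc3ccccc3)Oc3ccccc3
F6 | step 7 | (2Z)-3-methylpent-2-en-4-ynal | C#C/C(C)=C\C=O
F7 | step 7 | (4R,5S)-5-{[(tert-butyldiphenylsilyl)oxy]methyl}-4-[(1R,2Z)-1-hydroxy-3-methylpent-2-en-4-yn-1-yl]-3-methylideneoxolan-2-one | C=C1C(=O)O[C@H](CO[Si](c2ccccc2)(c2ccccc2)C(C)(C)C)[C@H]1[C@H](O)/C=C(/C)C#C
F8 | step 15 | 2-(diphenoxyphosphoryl)propanoate ester of 21 | CC(C(=O)O[C@H]1[C@@H]2[C@H]3/C=C(/C)C(=O)O[C@@](C)(C#C)[C@H]1OC[C@H]2C(=O)O3)P(=O)(Oc4ccccc4)Oc4ccccc4
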